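**Retrosynthetic overview**
- Ring E last: C20 comes from face-selective hydrogenation of a γ-pyrrolyl α-methylbutenolide; its C3–C18 bond and C18 come from a new catalytic asymmetric Friedel–Crafts butenolidation of the des-lactonyl pyrrole with 5-hydroxy-3-methylfuranone.
- Rings A (pyrrole) and C (azepine) form together from a keto lactone: N-deprotection, seven-membered ketimine, Hantzsch-type annulation with chloroacetaldehyde; C13 is then set by kinetic protonation of the lactone enolate.
- Ring D: Ueno–Stork radical cyclisation of a bromoacetal onto a γ-hydroxy enone (C12–C13 bond cis to C11–O), then acetal to lactone.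
- Ring B with C9/C10/C11: (R)-4-silyloxycyclohexenone, anti ethyl conjugate addition, then trans α-alkylation with a C4N allylic bromide.
- Ring order: B (bought) → D → C and A → E.

Assumption: (R)-4-(tert-butyldimethylsilyloxy)cyclohex-2-en-1-one and racemic 5-hydroxy-3-methylfuran-2(5H)-one are taken as purchasable catalogue building blocks.

Atom labels (tuberostemonine skeleton): ring A pyrrole N4/C3/C2/C1/C9a; ring C azepine N4/C5–C9/C9a; ring B C1/C9a/C9/C10/C11/C12 with ethyl on C10; ring D lactone C11–O–C14(=O)–C13(CH3)–C12; ring E lactone C18–C19–C20(CH3)–C21(=O)–O on C3. The target is 9R,10R,11S,12R,13R,18S,20S.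

**Step 1**
Reactants: 1 (E)-1,4-dibromobut-2-ene; 2 di-tert-butyl iminodicarboxylate
Product: 3 di-tert-butyl N-[(2E)-4-bromobut-2-en-1-yl]imidodicarbonate
Conditions: K2CO3 (1.5 equiv), 1 (3 equiv), DMF, 0 °C to rt
Reagents that add atoms: none
Why: SN2 N-alkylation of the imide anion by the allylic dibromide (Gabriel-type), with excess 1 holding the reaction at mono-substitution; no stereocentre is formed and the E alkene is untouched.

**Step 2**
Reactants: 4 (4R)-4-(tert-butyldimethylsilyloxy)cyclohex-2-en-1-one; 3 di-tert-butyl N-[(2E)-4-bromobut-2-en-1-yl]imidodicarbonate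
Product: 6 (2R,3R,4R)-2-[(2E)-4-[bis(tert-butoxycarbonyl)amino]but-2-en-1-yl]-4-(tert-butyldimethylsilyloxy)-3-ethylcyclohexan-1-one, via bromomagnesium enolate 5 (not isolated)
Conditions: EtMgBr (1.3 equiv), CuBr·SMe2 (10 mol %), THF, −78 °C; then DMPU, 3 (1.5 equiv), −78 to 0 °C
Reagents that add atoms: ethylmagnesium bromide, CC[Mg]Br
Why: Copper-catalysed conjugate addition of the ethyl Grignard reagent occurs anti to the C4 silyloxy group (sets C10) and enolate 5 is then alkylated by the allylic bromide anti to the new ethyl group (sets C9), a tandem conjugate addition–enolate alkylation giving the all-trans, all-equatorial ketone.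

**Step 3**
Reactants: 6 (2R,3R,4R)-2-[(2E)-4-[bis(tert-butoxycarbonyl)amino]but-2-en-1-yl]-4-(tert-butyldimethylsilyloxy)-3-ethylcyclohexan-1-one
Product: 7 (2R,3R,4R)-2-[4-[bis(tert-butoxycarbonyl)amino]butyl]-4-(tert-butyldimethylsilyloxy)-3-ethylcyclohexan-1-one
Conditions: H2 (1 atm), 5% Pt/C, EtOAc, rt
Reagents that add atoms: none
Why: Catalytic hydrogenation reduces only the isolated disubstituted alkene (ketone, silyl ether and imide are inert here), removing an E alkene that could neither sit in the later seven-membered ring nor stay passive in the radical step.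

**Step 4**
Reactants: 7 (2R,3R,4R)-2-[4-[bis(tert-butoxycarbonyl)amino]butyl]-4-(tert-butyldimethylsilyloxy)-3-ethylcyclohexan-1-one
Product: 9 (4R,5R,6R)-6-[4-[bis(tert-butoxycarbonyl)amino]butyl]-4-(tert-butyldimethylsilyloxy)-5-ethylcyclohex-2-en-1-one, via trimethylsilyl enol ether 8 (not isolated)
Conditions: LiN(iPr)2 (1.1 equiv), THF, −78 °C, then Me3SiCl; then Pd(OAc)2 (10 mol %), O2 (1 atm), DMSO, rt
Reagents that add atoms: none
Why: Kinetic deprotonation takes the less hindered α-CH2 and not the substituted C9–H, and Saegusa–Ito dehydrogenation of enol ether 8 gives the enone needed as radical acceptor without touching C9, C10 or C11.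

**Step 5**
Reactants: 9 (4R,5R,6R)-6-[4-[bis(tert-butoxycarbonyl)amino]butyl]-4-(tert-butyldimethylsilyloxy)-5-ethylcyclohex-2-en-1-one
Product: 10 (4R,5R,6R)-6-[4-[bis(tert-butoxycarbonyl)amino]butyl]-5-ethyl-4-hydroxycyclohex-2-en-1-one
Conditions: HF·pyridine, pyridine, THF, 0 °C to rt
Reagents that add atoms: none
Why: Buffered fluoride desilylation frees the C11 hydroxyl without β-elimination, aromatisation or loss of the Boc groups.

**Step 6**
Reactants: 10 (4R,5R,6R)-6-[4-[bis(tert-butoxycarbonyl)amino]butyl]-5-ethyl-4-hydroxycyclohex-2-en-1-one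
Product: 11 (4R,5R,6R)-6-[4-[bis(tert-butoxycarbonyl)amino]butyl]-4-(2-bromo-1-ethoxypropoxy)-5-ethylcyclohex-2-en-1-one (mixture at the two acetal-chain centres)
Conditions: ethyl prop-1-enyl ether (3 equiv), NBS (1.5 equiv), CH2Cl2, −40 to 0 °C
Reagents that add atoms: ethyl prop-1-enyl ether, CC=COCC; N-bromosuccinimide, O=C1CCC(=O)N1Br
Why: Bromoacetalisation, in which NBS brominates the electron-rich enol ether and the C11 alcohol captures the bromo-oxocarbenium ion, installs the Ueno–Stork tether; the two new side-chain centres are inconsequential.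

**Step 7**
Reactants: 11 (4R,5R,6R)-6-[4-[bis(tert-butoxycarbonyl)amino]butyl]-4-(2-bromo-1-ethoxypropoxy)-5-ethylcyclohex-2-en-1-one
Product: 12 (3aS,6R,7R,7aR)-6-[4-[bis(tert-butoxycarbonyl)amino]butyl]-2-ethoxy-7-ethyl-3-methyloctahydro-1-benzofuran-5-one (cis-fused; mixture at C2 and C3 of the furanose ring)
Conditions: Bu3SnH (1.3 equiv, syringe pump), AIBN (0.1 equiv), benzene, 80 °C
Reagents that add atoms: none
Why: Ueno–Stork 5-exo-trig radical cyclisation onto the enone β-carbon, where the two-atom O-tether forces the C12–C13 bond onto the face of the C11–O bond (cis ring fusion, sets C12) and the resulting α-keto radical is reduced by the stannane.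

**Step 8**
Reactants: 12 (3aS,6R,7R,7aR)-6-[4-[bis(tert-butoxycarbonyl)amino]butyl]-2-ethoxy-7-ethyl-3-methyloctahydro-1-benzofuran-5-one
Product: 13 (3aS,6R,7R,7aS)-6-[4-[bis(tert-butoxycarbonyl)amino]butyl]-7-ethyl-3-methylhexahydro-1-benzofuran-2,5(3H,4H)-dione (C3 epimers)
Conditions: CrO3, H2SO4, H2O, acetone, 0 °C, 20 min
Reagents that add atoms: water, O
Why: Jones oxidation hydrolyses the cyclic ethyl acetal to the lactol and oxidises it to the γ-lactone in one operation, the brief cold acidic conditions leaving the Boc groups and the ketone intact.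

**Step 9**
Reactants: 13 (3aS,6R,7R,7aS)-6-[4-[bis(tert-butoxycarbonyl)amino]butyl]-7-ethyl-3-methylhexahydro-1-benzofuran-2,5(3H,4H)-dione
Product: 16 des-lactonyl pyrrole lactone (rings A/B/C/D; 9R,10R,11S,12R; C13 epimers), via amino ketone 14 (not isolated), via cyclic ketimine 15 (not isolated)
Conditions: HCl (4 M in dioxane), CH2Cl2, 0 °C to rt, evaporate; then ClCH2CHO (50% aq, 1.5 equiv), NaHCO3, EtOH, 60 °C
Reagents that add atoms: chloroacetaldehyde, O=CCCl
Why: Acidolysis of both Boc groups releases amine 14, which condenses with the C9a ketone to the seven-membered ketimine 15 (ring C), and Hantzsch-type annulation of its enamine tautomer with chloroacetaldehyde (C-alkylation then N-condensation or the reverse, both converging) aromatises to the pyrrole (ring A), the trans arrangement at C9 being the thermodynamic one should the ketimine enolise that way.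

**Step 10**
Reactants: 16 des-lactonyl pyrrole lactone (C13 epimers)
Product: 18 (9R,10R,11S,12R,13R)-des-lactonyl pyrrole lactone (single C13 epimer), via lithium enolate 17 (not isolated)
Conditions: LiN(iPr)2 (1.3 equiv), THF, −78 °C, 1 h; then pivalic acid (3 equiv) in THF, −78 °C
Reagents that add atoms: none
Why: Deprotonation gives the planar lactone enolate 17 and kinetic protonation by the bulky acid from the convex face (anti to the pyrrole carbon on C12) places H13 cis to H12, converging both epimers on the 13R isomer with the methyl on the concave face.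

**Step 11**
Reactants: 18 (9R,10R,11S,12R,13R)-des-lactonyl pyrrole lactone; 19 5-hydroxy-3-methylfuran-2(5H)-one
Product: 20 (9R,10R,11S,12R,13R,18S)-3-(4-methyl-5-oxo-2,5-dihydrofuran-2-yl) pyrrole lactone (γ-pyrrolyl butenolide)
Conditions: IDPi Brønsted acid [BINOL-derived imidodiphosphorimidate, 3,3'-bis(3,5-(CF3)2C6H3), N-triflyl] (5 mol %), 19 (1.5 equiv), 5 Å MS, toluene, −40 °C (catalyst antipode fixed by a pilot run for 18S)
Reagents that add atoms: none
Why: Proposed new method: the confined chiral acid ionises pseudo-acid 19 (ring-chain tautomer of (Z)-2-methyl-4-oxobut-2-enoic acid) to an acyloxocarbenium/chiral-anion contact ion pair, the free pyrrole α-carbon C3 (the most nucleophilic position of 18) attacks one face inside the catalyst pocket and rearomatisation returns the acid, so the C3–C18 bond and the 18S centre are set under catalyst control because the ring B/D centres are too remote to bias it; the closest known reactions are Brønsted-acid-catalysed asymmetric Friedel–Crafts alkylations of pyrroles and indoles with N-acyliminium ions from hydroxylactams and the racemic acid-promoted arylation of γ-hydroxybutenolides.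

**Step 12**
Reactants: 20 (9R,10R,11S,12R,13R,18S)-γ-pyrrolyl butenolide
Product: 21 target CNP0232452.6 (9R,10R,11S,12R,13R,18S,20S)
Conditions: H2 (3 atm), 5% Rh/Al2O3, EtOAc, rt
Reagents that add atoms: none
Why: Heterogeneous hydrogenation delivers H2 to the butenolide face anti to the bulky pyrrolyl group on C18, so the C20 methyl ends cis to the pyrrole (20S), with Rh/Al2O3 chosen to avoid hydrogenolysis of the allylic pyrrolylcarbinyl C–O bond.

**Compound list**
1 | (E)-1,4-dibromobut-2-ene | BrC/C=C/CBr | starting material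
2 | di-tert-butyl iminodicarboxylate | CC(C)(C)OC(=O)NC(=O)OC(C)(C)C | starting material
3 | di-tert-butyl N-[(2E)-4-bromobut-2-en-1-yl]imidodicarbonate | BrC/C=C/CN(C(=O)OC(C)(C)C)C(=O)OC(C)(C)C | intermediate
4 | (4R)-4-(tert-butyldimethylsilyloxy)cyclohex-2-en-1-one | O=C1C=C[C@H](O[Si](C)(C)C(C)(C)C)CC1 | starting material
5 | bromomagnesium (3R,4R)-4-(tert-butyldimethylsilyloxy)-3-ethylcyclohex-1-en-1-olate | CC[C@H]1[C@H](O[Si](C)(C)C(C)(C)C)CCC(O[Mg]Br)=C1 | intermediate (not isolated)
6 | (2R,3R,4R)-2-[(2E)-4-[bis(tert-butoxycarbonyl)amino]but-2-en-1-yl]-4-(tert-butyldimethylsilyloxy)-3-ethylcyclohexan-1-one | CC[C@H]1[C@H](O[Si](C)(C)C(C)(C)C)CCC(=O)[C@@H]1C/C=C/CN(C(=O)OC(C)(C)C)C(=O)OC(C)(C)C | intermediate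
7 | (2R,3R,4R)-2-[4-[bis(tert-butoxycarbonyl)amino]butyl]-4-(tert-butyldimethylsilyloxy)-3-ethylcyclohexan-1-one | CC[C@H]1[C@H](O[Si](C)(C)C(C)(C)C)CCC(=O)[C@@H]1CCCCN(C(=O)OC(C)(C)C)C(=O)OC(C)(C)C | intermediate
8 | (4R,5R,6R)-6-[4-[bis(tert-butoxycarbonyl)amino]butyl]-4-(tert-butyldimethylsilyloxy)-5-ethyl-1-(trimethylsilyloxy)cyclohex-1-ene | CC[C@H]1[C@H](O[Si](C)(C)C(C)(C)C)CC=C(O[Si](C)(C)C)[C@@H]1CCCCN(C(=O)OC(C)(C)C)C(=O)OC(C)(C)C | intermediate (not isolated)
9 | (4R,5R,6R)-6-[4-[bis(tert-butoxycarbonyl)amino]butyl]-4-(tert-butyldimethylsilyloxy)-5-ethylcyclohex-2-en-1-one | CC[C@H]1[C@H](O[Si](C)(C)C(C)(C)C)C=CC(=O)[C@@H]1CCCCN(C(=O)OC(C)(C)C)C(=O)OC(C)(C)C | intermediate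
10 | (4R,5R,6R)-6-[4-[bis(tert-butoxycarbonyl)amino]butyl]-5-ethyl-4-hydroxycyclohex-2-en-1-one | CC[C@H]1[C@H](O)C=CC(=O)[C@@H]1CCCCN(C(=O)OC(C)(C)C)C(=O)OC(C)(C)C | intermediate
11 | (4R,5R,6R)-6-[4-[bis(tert-butoxycarbonyl)amino]butyl]-4-(2-bromo-1-ethoxypropoxy)-5-ethylcyclohex-2-en-1-one, mixture at the two acetal-chain centres | CC[C@H]1[C@H](OC(OCC)C(C)Br)C=CC(=O)[C@@H]1CCCCN(C(=O)OC(C)(C)C)C(=O)OC(C)(C)C | intermediate
12 | (3aS,6R,7R,7aR)-6-[4-[bis(tert-butoxycarbonyl)amino]butyl]-2-ethoxy-7-ethyl-3-methyloctahydro-1-benzofuran-5-one, cis-fused, mixture at C2 and C3 | CC[C@H]1[C@@H]2OC(OCC)C(C)[C@@H]2CC(=O)[C@@H]1CCCCN(C(=O)OC(C)(C)C)C(=O)OC(C)(C)C | intermediate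
13 | (3aS,6R,7R,7aS)-6-[4-[bis(tert-butoxycarbonyl)amino]butyl]-7-ethyl-3-methylhexahydro-1-benzofuran-2,5(3H,4H)-dione, C3 epimers | CC[C@H]1[C@@H]2OC(=O)C(C)[C@@H]2CC(=O)[C@@H]1CCCCN(C(=O)OC(C)(C)C)C(=O)OC(C)(C)C | intermediate
14 | (3aS,6R,7R,7aS)-6-(4-aminobutyl)-7-ethyl-3-methylhexahydro-1-benzofuran-2,5(3H,4H)-dione, C3 epimers | CC[C@H]1[C@@H]2OC(=O)C(C)[C@@H]2CC(=O)[C@@H]1CCCCN | intermediate (not isolated)
15 | (9R,10R,11S,12S)-tricyclic lactone ketimine: ring B fused to ring D lactone and to a seven-membered cyclic imine C9a=N4 (ring C), C13 epimers | CC[C@H]1[C@@H]2OC(=O)C(C)[C@@H]2CC(=NCCCC3)[C@@H]13 | intermediate (not isolated)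
16 | (9R,10R,11S,12R)-des-lactonyl pyrrole lactone: 4,5,6,7-tetrahydroindole with N1 and C7 bridged by (CH2)4, cis-fused α-methyl-γ-butyrolactone on C4/C5 (O on C5), ethyl on C6, pyrrole C2–H and C3–H free; C13 epimers | CC[C@H]1[C@@H]2OC(=O)C(C)[C@@H]2c2ccn3c2[C@@H]1CCCC3 | intermediate
17 | lithium enolate of 16 (C13=C14–OLi) | CC[C@H]1[C@@H]2OC(O[Li])=C(C)[C@@H]2c2ccn3c2[C@@H]1CCCC3 | intermediate (not isolated)
18 | (9R,10R,11S,12R,13R)-des-lactonyl pyrrole lactone, H11/H12/H13 all cis | CC[C@H]1[C@@H]2OC(=O)[C@H](C)[C@@H]2c2ccn3c2[C@@H]1CCCC3 | intermediate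
19 | 5-hydroxy-3-methylfuran-2(5H)-one (racemic pseudo-acid) | CC1=CC(O)OC1=O | starting material
20 | (9R,10R,11S,12R,13R,18S)-γ-pyrrolyl butenolide: 18 carrying (2S)-4-methyl-5-oxo-2,5-dihydrofuran-2-yl on pyrrole C3 | CC[C@H]1[C@@H]2OC(=O)[C@H](C)[C@@H]2c2cc([C@@H]3C=C(C)C(=O)O3)n3c2[C@@H]1CCCC3 | intermediate
21 | target CNP0232452.6, (9R,10R,11S,12R,13R,18S,20S) | CC[C@H]1[C@@H]2OC(=O)[C@H](C)[C@@H]2c2cc([C@@H]3C[C@H](C)C(=O)O3)n3c2[C@@H]1CCCC3 | target

**Step count and risk**
Total steps: 12. Longest linear sequence: 12 steps (1 → 21; 11 steps from 4).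

Three steps most likely to fail:

Step 11 (the proposed new step): the acyloxocarbenium ion may form too slowly, the N-alkylpyrrole offers no hydrogen-bond handle to the catalyst, and the product can re-ionise at C18. The fallback uses known chemistry and runs from 18 to 21. Friedel–Crafts acylation of 18 at C3 with (S)-methylsuccinic anhydride (Et2AlCl, CH2Cl2, 0 °C, attack at the less hindered carbonyl) gives the γ-keto acid F4. Asymmetric transfer hydrogenation (RuCl(p-cymene)[(S,S)-TsDPEN], HCO2H/Et3N, rt) gives the (18S)-hydroxy acid F5, which lactonises on standing or with EDC·HCl to 21. C20 then comes from the chiral pool and C18 from the reduction catalyst.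

Step 9 (one-pot ring A/C annulation): the seven-membered ketimine may form sluggishly, and chloroacetaldehyde can over-alkylate the free amine. The fallback runs from 13 to 16 by a stepwise Paal–Knorr approach. Regioselective ketone enolate allylation of 13 (LiN(SiMe3)2, THF, −78 °C, allyl bromide) gives the C1-allyl keto lactone F2. Ozonolysis (O3, CH2Cl2/MeOH, −78 °C; Me2S) gives the 1,4-keto aldehyde F3. Boc removal (HCl in dioxane) and intramolecular Paal–Knorr condensation (NaOAc, AcOH, 60 °C) then close rings C and A to give 16.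

Step 2 (tandem addition–alkylation with the functionalised bromide 3): proton transfer and polyalkylation of the magnesium enolate are the risks. The fallback runs from 4 to 6. The same copper-catalysed ethyl addition to 4 is trapped with allyl bromide (a far more reliable electrophile) to give the 2-allyl ketone F1. The nitrogen-bearing chain is then built by olefin cross-metathesis of F1 with commercial di-tert-butyl N-allylimidodicarbonate (3 equiv, Hoveyda–Grubbs second-generation catalyst, CH2Cl2, 40 °C). This returns to the route at 6, as an E/Z mixture whose two isomers both give 7 in step 3.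

**Further compounds**
F1 | step 2 | (2R,3R,4R)-2-allyl-4-(tert-butyldimethylsilyloxy)-3-ethylcyclohexan-1-one | CC[C@H]1[C@H](O[Si](C)(C)C(C)(C)C)CCC(=O)[C@@H]1CC=C
F2 | step 9 | (3aS,6R,7R,7aS)-4-allyl-6-[4-[bis(tert-butoxycarbonyl)amino]butyl]-7-ethyl-3-methylhexahydro-1-benzofuran-2,5(3H,4H)-dione, mixture at C3 and C4 | CC[C@H]1[C@@H]2OC(=O)C(C)[C@@H]2C(CC=C)C(=O)[C@@H]1CCCCN(C(=O)OC(C)(C)C)C(=O)OC(C)(C)C
F3 | step 9 | (3aS,6R,7R,7aS)-6-[4-[bis(tert-butoxycarbonyl)amino]butyl]-7-ethyl-3-methyl-4-(2-oxoethyl)hexahydro-1-benzofuran-2,5(3H,4H)-dione, mixture at C3 and C4 | CC[C@H]1[C@@H]2OC(=O)C(C)[C@@H]2C(CC=O)C(=O)[C@@H]1CCCCN(C(=O)OC(C)(C)C)C(=O)OC(C)(C)C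
F4 | step 11 | (9R,10R,11S,12R,13R,20S)-γ-keto acid: 18 carrying C(=O)CH2CH(CH3)CO2H on pyrrole C3 | CC[C@H]1[C@@H]2OC(=O)[C@H](C)[C@@H]2c2cc(C(=O)C[C@H](C)C(=O)O)n3c2[C@@H]1CCCC3
F5 | step 11 | (9R,10R,11S,12R,13R,18S,20S)-γ-hydroxy acid: 18 carrying CH(OH)CH2CH(CH3)CO2H on pyrrole C3 | CC[C@H]1[C@@H]2OC(=O)[C@H](C)[C@@H]2c2cc([C@@H](O)C[C@H](C)C(=O)O)n3c2[C@@H]1CCCC3
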